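**Retrosynthetic overview**
1. The C4(middle)–C6(bottom) bond is cut last. In the same move ring C of the middle unit is contracted, from the chroman to a cis-2-aryl-2,3-dihydrobenzofuran-3-carbaldehyde whose formyl carbon is the future C4. The partner is an 8-bromo-capped bottom unit.
2. Enabling feature: C4 of the middle unit lies between carbinol carbon C3 and C4a of ring A. C4a is ortho/para to O1, O5 and O7, and O3 and the C4 aryl group are anti. Ring A can therefore migrate from C3 to an acyloxy-activated formyl carbon through a phenonium ion, an acetate oxygen enters at C3 from the rear, and the new C4 cation takes up the arene anti to it.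
3. The C4(top)–C8(middle) bond is cut next, giving a 4-alkoxy-8-bromoflavan electrophile and a dihydrobenzofuran ester. Top and bottom units are bought as (−)-epicatechin.
4. The dihydrobenzofuran comes from one enantioselective dirhodium-carbene C–H insertion. It sets two stereocentres, which are relayed to C2, C3 and C4 of the middle unit.
5. Ring order: the rings of the top and bottom units are bought. The five-membered ring is made in step 9 and joined to the top unit in step 10. It is enlarged from five to six members together with the last interflavan bond in step 12, and deprotection follows.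

Key step: step 12

Assumption: one enantiomer of Rh2(PTTL)4 is taken to give the (2S,3R) cis ester in step 9. The sense of induction is to be established on the first run.

Step 1
Reactants: 1 (−)-epicatechin
Product: 2 5,7,3',4'-tetra-O-benzyl-(−)-epicatechin
Conditions: BnBr (4.4 equiv), K2CO3, DMF, 0 °C → rt, Ar
Reagents that add atoms: benzyl bromide BrCc1ccccc1
Why: Williamson ether synthesis: carbonate deprotonates only the four phenols, so the C3 alcohol stays free and no stereocentre is touched.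

Step 2
Reactants: 2 5,7,3',4'-tetra-O-benzyl-(−)-epicatechin
Product: 3 3,5,7,3',4'-penta-O-benzyl-(−)-epicatechin
Conditions: NaH, BnBr, DMF, 0 °C → rt
Reagents that add atoms: benzyl bromide BrCc1ccccc1
Why: Williamson ether synthesis on the sodium alkoxide of the C3 alcohol gives a protecting group that survives the later hydride, Lewis-acid and methoxide steps and leaves in the final hydrogenolysis.

Step 3
Reactants: 3 3,5,7,3',4'-penta-O-benzyl-(−)-epicatechin
Product: 4 8-bromo-3,5,7,3',4'-penta-O-benzyl-(−)-epicatechin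
Conditions: NBS (1.0 equiv), CH2Cl2, −78 °C → 0 °C
Reagents that add atoms: N-bromosuccinimide O=C1CCC(=O)N1Br
Why: Electrophilic aromatic bromination takes place at C8, the most nucleophilic ring-A position of 5,7-di-O-alkylated flavans, and the bromine serves as a cap that blocks C8 in both later couplings.

Step 4
Reactants: 4 8-bromo-3,5,7,3',4'-penta-O-benzyl-(−)-epicatechin
Product: 5 8-bromo-4β-(2-ethoxyethoxy)-3,5,7,3',4'-penta-O-benzyl-(−)-epicatechin
Conditions: DDQ, 2-ethoxyethanol, CH2Cl2, rt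
Reagents that add atoms: 2-ethoxyethanol OCCOCC
Why: DDQ benzylic oxidation: hydride abstraction from C4 gives the ring-A-stabilised cation, which the alcohol traps anti to the 3-benzyloxy group to set the 4β (3,4-trans) ether.

Step 5
Reactants: 6 2',4',6'-trihydroxyacetophenone
Product: 7 2'-hydroxy-4',6'-bis{[4-(trifluoromethyl)benzyl]oxy}acetophenone
Conditions: 4-CF3C6H4CH2Br (2.1 equiv), K2CO3, acetone, reflux
Reagents that add atoms: 4-(trifluoromethyl)benzyl bromide BrCc1ccc(cc1)C(F)(F)F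
Why: Williamson ether synthesis: the hydroxyl that stays hydrogen-bonded to the acetyl group is the least reactive, so alkylation should stop at the 4',6'-diether.

Step 6
Reactants: 7 2'-hydroxy-4',6'-bis{[4-(trifluoromethyl)benzyl]oxy}acetophenone; 8 3,4-bis(benzyloxy)benzyl chloride
Product: 9 2'-{[3,4-bis(benzyloxy)benzyl]oxy}-4',6'-bis{[4-(trifluoromethyl)benzyl]oxy}acetophenone
Conditions: K2CO3, KI (cat.), DMF, 70 °C
Reagents that add atoms: none
Why: Williamson ether synthesis at higher temperature alkylates the chelated phenol by the reactive benzylic chloride and brings in ring B together with the future C2.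

Step 7
Reactants: 9 2'-{[3,4-bis(benzyloxy)benzyl]oxy}-4',6'-bis{[4-(trifluoromethyl)benzyl]oxy}acetophenone
Product: 10 methyl 2-(2-{[3,4-bis(benzyloxy)benzyl]oxy}-4,6-bis{[4-(trifluoromethyl)benzyl]oxy}phenyl)acetate
Conditions: Tl(NO3)3·3H2O, MeOH/HC(OMe)3, rt
Reagents that add atoms: methanol CO
Why: Oxidative 1,2-aryl migration of an aryl methyl ketone by trivalent thallium (through the enol ether, the electron-rich aryl group shifting to the thallated carbon) gives the methyl arylacetate.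

Step 8
Reactants: 10 methyl 2-(2-{[3,4-bis(benzyloxy)benzyl]oxy}-4,6-bis{[4-(trifluoromethyl)benzyl]oxy}phenyl)acetate
Product: 11 methyl 2-diazo-2-(2-{[3,4-bis(benzyloxy)benzyl]oxy}-4,6-bis{[4-(trifluoromethyl)benzyl]oxy}phenyl)acetate
Conditions: 4-acetamidobenzenesulfonyl azide, DBU, MeCN, 0 °C → rt
Reagents that add atoms: 4-acetamidobenzenesulfonyl azide CC(=O)Nc1ccc(cc1)S(=O)(=O)N=[N+]=[N-]
Why: Regitz diazo transfer to the benzylic ester enolate gives the donor/acceptor diazo ester.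

Step 9
Reactants: 11 methyl 2-diazo-2-(2-{[3,4-bis(benzyloxy)benzyl]oxy}-4,6-bis{[4-(trifluoromethyl)benzyl]oxy}phenyl)acetate
Product: 12 methyl (2S,3R)-cis-2-[3,4-bis(benzyloxy)phenyl]-4,6-bis{[4-(trifluoromethyl)benzyl]oxy}-2,3-dihydro-1-benzofuran-3-carboxylate
Conditions: Rh2(PTTL)4 (1 mol %, enantiomer chosen for the configuration of 12), toluene, −60 °C
Reagents that add atoms: none
Why: Intramolecular C–H insertion of a donor/acceptor dirhodium carbene into the 1,5-related benzylic ether C–H closes the five-membered ring, the chiral carboxylate ligands set C2 and C3 together in the kinetically favoured cis sense, and the hydridic C–H next to the dialkoxyphenyl ring should outrun that of the electron-poor 4-(trifluoromethyl)benzyl ether.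

Step 10
Reactants: 5 8-bromo-4β-(2-ethoxyethoxy)-3,5,7,3',4'-penta-O-benzyl-(−)-epicatechin; 12 methyl (2S,3R)-cis-2-[3,4-bis(benzyloxy)phenyl]-4,6-bis{[4-(trifluoromethyl)benzyl]oxy}-2,3-dihydro-1-benzofuran-3-carboxylate
Product: 13 top unit–dihydrobenzofuran ester (12 bearing at C7 the 4β-linked flavan-4-yl residue of 5)
Conditions: Me3SiOTf (0.1 equiv), 12 (1.5 equiv), CH2Cl2, −78 °C
Reagents that add atoms: none
Why: Friedel–Crafts-type interflavan coupling: Me3SiOTf ionises the C4 ether of 5, the cation is attacked anti to the 3-benzyloxy group (4β) by C7 of 12, the position next to the ring oxygen that corresponds to the preferred C8 of flavans, while the bromine of 5 prevents self-condensation.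

Step 11
Reactants: 13 top unit–dihydrobenzofuran ester
Product: 14 top unit–dihydrobenzofuran aldehyde ((2S,3R)-cis-3-carbaldehyde)
Conditions: i-Bu2AlH (1.1 equiv), toluene/CH2Cl2, −78 °C; MeOH, then aq. potassium sodium tartrate; crude product used at once
Reagents that add atoms: none
Why: Partial reduction of an ester: the tetrahedral aluminium hemiacetal of the hindered ester persists at −78 °C and releases the aldehyde only on work-up, so the cis configuration at C3 is kept if the crude aldehyde is used at once.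

Step 12
Reactants: 14 top unit–dihydrobenzofuran aldehyde; 4 8-bromo-3,5,7,3',4'-penta-O-benzyl-(−)-epicatechin
Product: 17 fully protected epicatechin-(4β→8)-epicatechin-(4β→6)-epicatechin 3-O-acetylated in the middle unit, via gem-diacetate 15 (not isolated), via ring-enlarged diacetate 16 (not isolated)
Conditions: Ac2O (1.1 equiv), Me3SiOTf (0.2 equiv), CH2Cl2, −40 °C; then 4 (3 equiv), −40 → −10 °C; Et3N quench
Reagents that add atoms: acetic anhydride CC(=O)OC(C)=O
Why: Proposed new method: Me3SiOTf first turns the formyl group into the gem-diacetate 15 (acylal formation); loss of the acetate that lies antiperiplanar to the C3–C3a bond is assisted by the ipso carbon C3a, which is ortho/para to all three ring-A oxygens, and gives a spiro-cyclopropane (phenonium) ion by a 3-exo attack. The carbonyl oxygen of the remaining acetate then opens this ion at C3 from the face opposite to C3a (5-exo-tet closure to a 2-methyl-1,3-dioxolan-2-ylium ion), so that ring A has moved from C3 to the former formyl carbon, which enters the heterocycle as C4, and the five-membered ring has become the chroman, resting as diacetate 16. Reionisation at C4 gives the ring-A-stabilised benzylic cation, which is attacked by C6 of 4 (Friedel–Crafts alkylation). C2 is not touched, C3 is set by inversion (the cis aldehyde gives the 2,3-cis acetate), and C4 is set by attack anti to the bridging acetoxy group (3,4-trans, 4β). The closest known reaction types are the aryl-assisted solvolysis of 2-arylalkyl esters with 1,2-aryl shift, acyloxonium neighbouring-group participation, the ring contraction of flavanones to 2-aryl-2,3-dihydrobenzofuran-3-carboxylates by trivalent iodine or thallium (the same aryl shift run backwards) and the Lewis-acid coupling of 4-acyloxyflavans. The step needs aryl shift over hydride shift, C2–C3 fragmentation and cyclisation onto ring B, which is secured by the much higher π-nucleophilicity of C3a and by the rotamer that places the small acylal hydrogen between C2 and C3a so that no acetate stands antiperiplanar to H3, and it needs C6 attack in 4 without self-condensation, which is secured by the two bromine caps and by adding 4 only after 16 has formed.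

Step 13
Reactants: 17 fully protected trimer 3-O-acetylated in the middle unit
Product: 18 fully protected trimer with free 3-OH in the middle unit
Conditions: NaOMe (0.3 equiv), MeOH/THF, rt → 40 °C
Reagents that add atoms: none
Why: Zemplén transesterification removes the only ester, and benzylic ethers, aryl bromides and all stereocentres are inert to catalytic methoxide.

Step 14
Reactants: 18 fully protected trimer with free 3-OH in the middle unit
Product: 19 epicatechin-(4β→8)-epicatechin-(4β→6)-epicatechin (target)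
Conditions: H2 (1 atm), Pd(OH)2/C, Et3N (2.2 equiv), THF/MeOH/H2O, rt
Reagents that add atoms: none
Why: Catalytic hydrogenolysis cleaves all fourteen benzylic ethers and both C–Br bonds in one operation under near-neutral conditions (triethylamine takes up HBr), which avoids acid cleavage of the interflavan bonds and base epimerisation at C2.

**Compound list**

1 | (−)-epicatechin, (2R,3R)-2-(3,4-dihydroxyphenyl)chromane-3,5,7-triol | Oc1cc(O)c2c(c1)O[C@H](c1ccc(O)c(O)c1)[C@H](O)C2 | starting material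

2 | 5,7,3',4'-tetra-O-benzyl-(−)-epicatechin (2R,3R) | c1(OCc3ccccc3)cc(OCc3ccccc3)c2c(c1)O[C@H](c4ccc(OCc3ccccc3)c(OCc3ccccc3)c4)[C@H](O)C2 | intermediate

3 | 3,5,7,3',4'-penta-O-benzyl-(−)-epicatechin (2,3-cis) | c1(OCc3ccccc3)cc(OCc3ccccc3)c2c(c1)O[C@H](c4ccc(OCc3ccccc3)c(OCc3ccccc3)c4)[C@H](OCc3ccccc3)C2 | intermediate

4 | 8-bromo-3,5,7,3',4'-penta-O-benzyl-(−)-epicatechin (2,3-cis) | c1(OCc3ccccc3)cc(OCc3ccccc3)c2c(c1Br)O[C@H](c4ccc(OCc3ccccc3)c(OCc3ccccc3)c4)[C@H](OCc3ccccc3)C2 | intermediate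

5 | 8-bromo-4β-(2-ethoxyethoxy)-3,5,7,3',4'-penta-O-benzyl-(−)-epicatechin (2,3-cis-3,4-trans) | c1(OCc3ccccc3)cc(OCc3ccccc3)c2c(c1Br)O[C@H](c4ccc(OCc3ccccc3)c(OCc3ccccc3)c4)[C@H](OCc3ccccc3)[C@H]2OCCOCC | intermediate

6 | 2',4',6'-trihydroxyacetophenone | CC(=O)c1c(O)cc(O)cc1O | starting material

7 | 2'-hydroxy-4',6'-bis{[4-(trifluoromethyl)benzyl]oxy}acetophenone | CC(=O)c1c(O)cc(OCc3ccc(cc3)C(F)(F)F)cc1OCc3ccc(cc3)C(F)(F)F | intermediate

8 | 3,4-bis(benzyloxy)benzyl chloride | ClCc4ccc(OCc3ccccc3)c(OCc3ccccc3)c4 | starting material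

9 | 2'-{[3,4-bis(benzyloxy)benzyl]oxy}-4',6'-bis{[4-(trifluoromethyl)benzyl]oxy}acetophenone | CC(=O)c1c(OCc4ccc(OCc3ccccc3)c(OCc3ccccc3)c4)cc(OCc3ccc(cc3)C(F)(F)F)cc1OCc3ccc(cc3)C(F)(F)F | intermediate

10 | methyl 2-(2-{[3,4-bis(benzyloxy)benzyl]oxy}-4,6-bis{[4-(trifluoromethyl)benzyl]oxy}phenyl)acetate | COC(=O)Cc1c(OCc4ccc(OCc3ccccc3)c(OCc3ccccc3)c4)cc(OCc3ccc(cc3)C(F)(F)F)cc1OCc3ccc(cc3)C(F)(F)F | intermediate

11 | methyl 2-diazo-2-(2-{[3,4-bis(benzyloxy)benzyl]oxy}-4,6-bis{[4-(trifluoromethyl)benzyl]oxy}phenyl)acetate | COC(=O)C(=[N+]=[N-])c1c(OCc4ccc(OCc3ccccc3)c(OCc3ccccc3)c4)cc(OCc3ccc(cc3)C(F)(F)F)cc1OCc3ccc(cc3)C(F)(F)F | intermediate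

12 | methyl (2S,3R)-cis-2-[3,4-bis(benzyloxy)phenyl]-4,6-bis{[4-(trifluoromethyl)benzyl]oxy}-2,3-dihydro-1-benzofuran-3-carboxylate | c1(OCc3ccc(cc3)C(F)(F)F)cc(OCc3ccc(cc3)C(F)(F)F)c2c(c1)O[C@H](c4ccc(OCc3ccccc3)c(OCc3ccccc3)c4)[C@@H]2C(=O)OC | intermediate

13 | methyl (2S,3R)-cis-2-[3,4-bis(benzyloxy)phenyl]-7-[(4β)-8-bromo-3,5,7,3',4'-penta-O-benzylepicatechin-4-yl]-4,6-bis{[4-(trifluoromethyl)benzyl]oxy}-2,3-dihydro-1-benzofuran-3-carboxylate | c1(OCc3ccccc3)cc(OCc3ccccc3)c2c(c1Br)O[C@H](c4ccc(OCc3ccccc3)c(OCc3ccccc3)c4)[C@H](OCc3ccccc3)[C@H]2c5c(OCc3ccc(cc3)C(F)(F)F)cc(OCc3ccc(cc3)C(F)(F)F)c6c5O[C@H](c4ccc(OCc3ccccc3)c(OCc3ccccc3)c4)[C@@H]6C(=O)OC | intermediate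

14 | (2S,3R)-cis-3-carbaldehyde corresponding to ester 13 | c1(OCc3ccccc3)cc(OCc3ccccc3)c2c(c1Br)O[C@H](c4ccc(OCc3ccccc3)c(OCc3ccccc3)c4)[C@H](OCc3ccccc3)[C@H]2c5c(OCc3ccc(cc3)C(F)(F)F)cc(OCc3ccc(cc3)C(F)(F)F)c6c5O[C@H](c4ccc(OCc3ccccc3)c(OCc3ccccc3)c4)[C@@H]6C=O | intermediate

15 | gem-diacetate (acylal) of aldehyde 14, ring stereocentres unchanged | c1(OCc3ccccc3)cc(OCc3ccccc3)c2c(c1Br)O[C@H](c4ccc(OCc3ccccc3)c(OCc3ccccc3)c4)[C@H](OCc3ccccc3)[C@H]2c5c(OCc3ccc(cc3)C(F)(F)F)cc(OCc3ccc(cc3)C(F)(F)F)c6c5O[C@H](c4ccc(OCc3ccccc3)c(OCc3ccccc3)c4)[C@@H]6C(OC(C)=O)OC(C)=O | intermediate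

16 | ring-enlarged dimer: protected top unit (4β→8)-linked to a 2,3-cis-flavan-3,4β-diyl diacetate (the C4 configuration is of no consequence) | c1(OCc3ccccc3)cc(OCc3ccccc3)c2c(c1Br)O[C@H](c4ccc(OCc3ccccc3)c(OCc3ccccc3)c4)[C@H](OCc3ccccc3)[C@H]2c5c(OCc3ccc(cc3)C(F)(F)F)cc(OCc3ccc(cc3)C(F)(F)F)c6c5O[C@H](c4ccc(OCc3ccccc3)c(OCc3ccccc3)c4)[C@H](OC(C)=O)[C@H]6OC(C)=O | intermediate

17 | protected epicatechin-(4β→8)-epicatechin-(4β→6)-epicatechin: top and bottom units 8-bromo-penta-O-benzyl; middle unit 3-O-acetyl, 3',4'-di-O-benzyl, 5,7-bis-O-[4-(trifluoromethyl)benzyl]; all units 2,3-cis, both linkages 3,4-trans | c1(OCc3ccccc3)cc(OCc3ccccc3)c2c(c1Br)O[C@H](c4ccc(OCc3ccccc3)c(OCc3ccccc3)c4)[C@H](OCc3ccccc3)[C@H]2c5c(OCc3ccc(cc3)C(F)(F)F)cc(OCc3ccc(cc3)C(F)(F)F)c6c5O[C@H](c4ccc(OCc3ccccc3)c(OCc3ccccc3)c4)[C@H](OC(C)=O)[C@H]6c7c(OCc3ccccc3)c(Br)c8c(c7OCc3ccccc3)C[C@@H](OCc3ccccc3)[C@@H](c4ccc(OCc3ccccc3)c(OCc3ccccc3)c4)O8 | intermediate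

18 | compound 17 with free 3-OH in the middle unit | c1(OCc3ccccc3)cc(OCc3ccccc3)c2c(c1Br)O[C@H](c4ccc(OCc3ccccc3)c(OCc3ccccc3)c4)[C@H](OCc3ccccc3)[C@H]2c5c(OCc3ccc(cc3)C(F)(F)F)cc(OCc3ccc(cc3)C(F)(F)F)c6c5O[C@H](c4ccc(OCc3ccccc3)c(OCc3ccccc3)c4)[C@H](O)[C@H]6c7c(OCc3ccccc3)c(Br)c8c(c7OCc3ccccc3)C[C@@H](OCc3ccccc3)[C@@H](c4ccc(OCc3ccccc3)c(OCc3ccccc3)c4)O8 | intermediate

19 | epicatechin-(4β→8)-epicatechin-(4β→6)-epicatechin | Oc1cc(O)c2c(c1)O[C@H](c1ccc(O)c(O)c1)[C@H](O)[C@H]2c1c(O)cc(O)c2c1O[C@H](c1ccc(O)c(O)c1)[C@H](O)[C@H]2c1c(O)cc2c(c1O)C[C@@H](O)[C@@H](c1ccc(O)c(O)c1)O2 | target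

**Step count**

Total step count: 14. Longest linear sequence: 10 steps (steps 5–14, from 6 to 19).

**Steps most likely to fail**

1. Step 12. Ionisation of the acylal may be taken over by a 1,2-hydride shift or by cleavage of the C2–C3 bond. Either would be followed by aromatisation to a benzofuran or by loss of the C2 configuration. The aldehyde may also epimerise at C3 before it is acylated. The fallback uses known reaction types only, sets out from 14 and comes back at 17. It separates the ring enlargement from the C–C bond formation.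
 - 14 is reduced with NaBH4 to the primary alcohol F1.
 - MsCl/Et3N converts it into the mesylate F2.
 - Buffered acetolysis (KOAc, AcOH, 60 °C), an aryl-assisted solvolysis with 1,2-aryl shift, should give the ring-enlarged 2,3-cis 3-acetate F3, which still has a CH2 group at C4.
 - DDQ oxidation in the presence of 2-ethoxyethanol gives the 4β-(2-ethoxyethoxy) ether F4.
 - Me3SiOTf-catalysed coupling of F4 to 4 gives 17.

2. Step 9. The carbene may insert into the benzylic C–H of the neighbouring 4-(trifluoromethyl)benzyl ether, or facial control by the chiral catalyst may be insufficient. The fallback sets out from 11 and comes back at 13. It moves the stereo-differentiation to the coupling with the enantiopure top unit.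
 - Rh2(OAc)4 in CH2Cl2 gives the racemic cis ester, that is 12 together with its mirror image F5.
 - The mixture is coupled to 5 as in step 10.
 - 13 is separated by chromatography from the diastereomeric dimer F6.

3. Step 10. The cation may be attacked through C5 instead of C7 of the dihydrobenzofuran, or the nucleophile may be alkylated twice. The fallback sets out from 12 and comes back at 13. It fixes the site of bond formation beforehand.
 - NBS at −78 °C gives the 7-bromide F7.
 - Miyaura borylation (B2pin2, Pd(dppf)Cl2, KOAc, dioxane, 80 °C) gives the 7-pinacolboronate F8.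
 - Me3SiOTf-promoted ipso-substitution of the boronate by the cation from 5 gives 13.

**Further compounds**

F1 | step 12 | primary alcohol from 14, (2S,3S)-cis-3-(hydroxymethyl) compound | c1(OCc3ccccc3)cc(OCc3ccccc3)c2c(c1Br)O[C@H](c4ccc(OCc3ccccc3)c(OCc3ccccc3)c4)[C@H](OCc3ccccc3)[C@H]2c5c(OCc3ccc(cc3)C(F)(F)F)cc(OCc3ccc(cc3)C(F)(F)F)c6c5O[C@H](c4ccc(OCc3ccccc3)c(OCc3ccccc3)c4)[C@@H]6CO

F2 | step 12 | mesylate of F1 | c1(OCc3ccccc3)cc(OCc3ccccc3)c2c(c1Br)O[C@H](c4ccc(OCc3ccccc3)c(OCc3ccccc3)c4)[C@H](OCc3ccccc3)[C@H]2c5c(OCc3ccc(cc3)C(F)(F)F)cc(OCc3ccc(cc3)C(F)(F)F)c6c5O[C@H](c4ccc(OCc3ccccc3)c(OCc3ccccc3)c4)[C@@H]6COS(C)(=O)=O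

F3 | step 12 | ring-enlarged dimer, lower unit 2,3-cis-3-O-acetyl with CH2 at C4 | c1(OCc3ccccc3)cc(OCc3ccccc3)c2c(c1Br)O[C@H](c4ccc(OCc3ccccc3)c(OCc3ccccc3)c4)[C@H](OCc3ccccc3)[C@H]2c5c(OCc3ccc(cc3)C(F)(F)F)cc(OCc3ccc(cc3)C(F)(F)F)c6c5O[C@H](c4ccc(OCc3ccccc3)c(OCc3ccccc3)c4)[C@H](OC(C)=O)C6

F4 | step 12 | 4β-(2-ethoxyethoxy) derivative of F3 | c1(OCc3ccccc3)cc(OCc3ccccc3)c2c(c1Br)O[C@H](c4ccc(OCc3ccccc3)c(OCc3ccccc3)c4)[C@H](OCc3ccccc3)[C@H]2c5c(OCc3ccc(cc3)C(F)(F)F)cc(OCc3ccc(cc3)C(F)(F)F)c6c5O[C@H](c4ccc(OCc3ccccc3)c(OCc3ccccc3)c4)[C@H](OC(C)=O)[C@H]6OCCOCC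

F5 | step 9 | (2R,3S)-cis ester, mirror image of 12 | c1(OCc3ccc(cc3)C(F)(F)F)cc(OCc3ccc(cc3)C(F)(F)F)c2c(c1)O[C@@H](c4ccc(OCc3ccccc3)c(OCc3ccccc3)c4)[C@H]2C(=O)OC

F6 | step 9 | diastereomer of 13 with the (2R,3S)-cis dihydrobenzofuran | c1(OCc3ccccc3)cc(OCc3ccccc3)c2c(c1Br)O[C@H](c4ccc(OCc3ccccc3)c(OCc3ccccc3)c4)[C@H](OCc3ccccc3)[C@H]2c5c(OCc3ccc(cc3)C(F)(F)F)cc(OCc3ccc(cc3)C(F)(F)F)c6c5O[C@@H](c4ccc(OCc3ccccc3)c(OCc3ccccc3)c4)[C@H]6C(=O)OC

F7 | step 10 | 7-bromo derivative of 12 | c1(OCc3ccc(cc3)C(F)(F)F)cc(OCc3ccc(cc3)C(F)(F)F)c2c(c1Br)O[C@H](c4ccc(OCc3ccccc3)c(OCc3ccccc3)c4)[C@@H]2C(=O)OC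

F8 | step 10 | 7-(pinacolboronate) of 12 | c1(OCc3ccc(cc3)C(F)(F)F)cc(OCc3ccc(cc3)C(F)(F)F)c2c(c1B9OC(C)(C)C(C)(C)O9)O[C@H](c4ccc(OCc3ccccc3)c(OCc3ccccc3)c4)[C@@H]2C(=O)OC
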